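**Plan**

- Retrosynthesis: the C4 ketone is traced back to a C4 methyl ether, and ring C is then cut at O1–C2 and C3–C4. This gives a 4-methoxy ortho-quinone methide of ring A (from salicylaldehyde dimethyl acetal 10) and 2,2-dimethyl-6-vinylchroman 16.
- Enabling feature: ring C is O1, C8a, C4a and C4 (all delivered by ring A) plus C2 and C3. C2 carries an aryl group whose chroman oxygen is para, so the C2–C3 partner is an electron-rich styrene, and the oxygens at C5, C7 and C8a stabilise the methide.
- Acetal 10 is cut at C4a–C4 (ortho-formylation) and at C8–CH2 (ortho C-prenylation of bis-MOM phloroglucinol). Styrene 16 is cut at the aryl–vinyl bond (Suzuki–Miyaura) and at the dihydropyran ring (4-bromophenol plus isoprene).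
- Forward: ring A is bought as phloroglucinol, the dihydropyran ring of the chroman arises in step 5, and ring C closes last, in step 7. C4 oxidation and MOM removal finish the route.
- Stereochemistry: C2 (S) is set in step 7 by a chiral Brønsted acid. C4 is a temporary centre (2,4-cis) that is erased by the oxidation, and no later step touches C2.

Key step: step 7

Assumption: flavanone numbering (O1, C2, C3, C4, C4a, C5 to C8, C8a) is used for all flavan-type compounds; the sense of induction of the chiral acid in step 7 cannot be predicted with confidence, so the catalyst is defined as the enantiomer that delivers the (2S,4S) adduct.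

**Route**

Step 1
Reactants: 1 phloroglucinol; 2 chloromethyl methyl ether
Product: 3 3,5-bis(methoxymethoxy)phenol
Conditions: MOMCl (2.0 equiv), i-Pr2NEt (2.2 equiv), DMF/CH2Cl2, 0 °C to rt; chromatography
Reagents that add atoms: chloromethyl methyl ether (2), COCCl
Why: Williamson-type O-alkylation of the symmetric triol with two equivalents of MOMCl is a statistical protection that should give the bis-ether as the main fraction, the remaining hydroxyl being needed later as O1 and as the directing group.

Step 2
Reactants: 3 3,5-bis(methoxymethoxy)phenol; 4 prenyl bromide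
Product: 5 3,5-bis(methoxymethoxy)-2-(3-methylbut-2-en-1-yl)phenol
Conditions: NaH (1.05 equiv), toluene, 0 °C to rt; then prenyl bromide (1.0 equiv), rt
Reagents that add atoms: prenyl bromide (4), CC(C)=CCBr
Why: ortho-selective C-alkylation of a sodium phenoxide in a non-polar solvent, in which the tight ion pair delivers the allylic bromide to the ortho carbon; the two ortho positions of 3 are equivalent, so one 2-prenyl isomer is expected.

Step 3
Reactants: 5 3,5-bis(methoxymethoxy)-2-(3-methylbut-2-en-1-yl)phenol; 6 paraformaldehyde
Product: 8 2-hydroxy-4,6-bis(methoxymethoxy)-3-(3-methylbut-2-en-1-yl)benzaldehyde, via ortho-hydroxymethyl phenol 7 (not isolated)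
Conditions: MgCl2 (2 equiv), Et3N (4 equiv), (CH2O)n (6 equiv), MeCN, reflux; dilute aq. HCl work-up at 0 °C
Reagents that add atoms: paraformaldehyde (6), C=O
Why: Casnati–Skattebøl ortho-formylation, in which the magnesium phenoxide is hydroxymethylated at the only free ortho position (the other carries the prenyl group) and the benzylic alkoxide 7 is oxidised by hydride transfer to a second formaldehyde, the para position staying untouched.

Step 4
Reactants: 8 2-hydroxy-4,6-bis(methoxymethoxy)-3-(3-methylbut-2-en-1-yl)benzaldehyde; 9 trimethyl orthoformate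
Product: 10 2-(dimethoxymethyl)-3,5-bis(methoxymethoxy)-6-(3-methylbut-2-en-1-yl)phenol
Conditions: HC(OMe)3 (neat, 10 equiv), PPTS (2 mol %), rt; Et3N quench, evaporation; used without chromatography
Reagents that add atoms: trimethyl orthoformate (9), COC(OC)OC
Why: acid-catalysed acetalisation driven by the orthoformate, which ends as methyl formate; the weak pyridinium acid should spare the MOM ethers and the prenyl group, and the easily ionised product is kept basic and is not exposed to silica.

Step 5
Reactants: 11 4-bromophenol; 12 isoprene
Product: 14 6-bromo-2,2-dimethylchroman, via 4-bromo-2-prenylphenol 13 (not isolated)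
Conditions: isoprene (1.5 equiv), AgOTf (5 mol %), ClCH2CH2Cl, rt, sealed vessel
Reagents that add atoms: isoprene (12), C=CC(C)=C
Why: Friedel–Crafts ortho-prenylation of the para-blocked phenol followed by Markovnikov hydroalkoxylation of the trisubstituted alkene of 13 (6-endo closure at the tertiary carbon), the known acid-type chroman annulation of phenols with isoprene.

Step 6
Reactants: 14 6-bromo-2,2-dimethylchroman; 15 vinylboronic acid pinacol ester
Product: 16 2,2-dimethyl-6-vinylchroman
Conditions: Pd(dppf)Cl2 (3 mol %), K2CO3 (3 equiv), 1,4-dioxane/H2O 4:1, 85 °C; stored cold with BHT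
Reagents that add atoms: vinylboronic acid pinacol ester (15), C=CB1OC(C)(C)C(C)(C)O1
Why: Suzuki–Miyaura coupling of an aryl bromide with a vinylboronate, a standard way to styrenes that leaves the chroman ether untouched.

Step 7
Reactants: 10 2-(dimethoxymethyl)-3,5-bis(methoxymethoxy)-6-(3-methylbut-2-en-1-yl)phenol; 16 2,2-dimethyl-6-vinylchroman
Product: 18 (2S,4S)-2-(2,2-dimethylchroman-6-yl)-4-methoxy-5,7-bis(methoxymethoxy)-8-(3-methylbut-2-en-1-yl)chroman (2,4-cis), via 4-methoxy ortho-quinone methide 17 (not isolated)
Conditions: 16 (2 equiv), N-triflylphosphoramide of 3,3'-bis(2,4,6-triisopropylphenyl)-1,1'-bi-2-naphthol (10 mol %; one enantiomer, chosen to give 18), 5 Å MS, toluene, −40 °C; Et3N quench at −40 °C; chromatography on Et3N-deactivated silica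
Reagents that add atoms: none
Why: Proposed new method: the chiral acid protonates one acetal methoxy group of 10 and methanol leaves, so that the aryl(methoxy)carbenium ion, in its phenol-deprotonated form the 4-methoxy ortho-quinone methide 17, sits hydrogen-bonded through the C8a oxygen to the chiral phosphoramide anion; the CH2 terminus of styrene 16 then attacks the methide carbon (C3–C4 bond) and the phenol oxygen captures the para-alkoxybenzyl cation (O1–C2 bond) in an asynchronous inverse-demand hetero-Diels–Alder reaction. The closest known reactions are the achiral acid-promoted cycloaddition of salicylaldehyde acetals with styrenes to 2,4-cis-4-alkoxyflavans and the chiral phosphoric acid or N-triflylphosphoramide catalysed (4+2) additions of styrenes to 4-aryl ortho-quinone methides; the new element is their combination on an oxocarbenium-type methide. Ring C closes in the (4+2) mode, the O1–C2 bond forming last, in the stepwise limit by 6-exo-trig capture of the benzylic cation. C4 is set by the anion, whose 3,3'-aryl groups shield one face of the bound methide, and C2 follows from C4 through the endo, chair-like closure that places the aryl and methoxy groups cis; the minor 2,4-trans isomer is removed by chromatography because it would give the (2R)-flavanone after oxidation. Regioselectivity (aryl at C2) comes from the polarisation of the styrene by the para chroman oxygen, and chemoselectivity for the styrene over the prenyl alkene from its higher nucleophilicity and its excess. The three oxygens of ring A allow ionisation by a moderately strong acid at −40 °C, conditions under which the MOM ethers and the prenyl group next to the free hydroxyl should survive.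

Step 8
Reactants: 18 (2S,4S)-2-(2,2-dimethylchroman-6-yl)-4-methoxy-5,7-bis(methoxymethoxy)-8-(3-methylbut-2-en-1-yl)chroman
Product: 20 (2S)-2-(2,2-dimethylchroman-6-yl)-5,7-bis(methoxymethoxy)-8-(3-methylbut-2-en-1-yl)chroman-4-one, via C4 hemiketal 19 (not isolated)
Conditions: DDQ (1.2 equiv), CH2Cl2/pH 7 phosphate buffer 10:1, 0 °C
Reagents that add atoms: water, O
Why: DDQ oxidative cleavage of an electron-rich benzylic ether, in which hydride is abstracted from C4 (the most hydridic C–H, flanked by the methoxy group and the trioxygenated ring A), water adds to the aryl(methoxy)carbenium ion and hemiketal 19 loses methanol; C2 is not involved and keeps its configuration.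

Step 9
Reactants: 20 (2S)-2-(2,2-dimethylchroman-6-yl)-5,7-bis(methoxymethoxy)-8-(3-methylbut-2-en-1-yl)chroman-4-one
Product: 21 euchrenone a16, (2S)-2-(2,2-dimethylchroman-6-yl)-5,7-dihydroxy-8-(3-methylbut-2-en-1-yl)chroman-4-one
Conditions: 3 M aq. HCl/MeOH 1:5, 45 °C, short reaction time; NaHCO3 work-up kept below pH 8
Reagents that add atoms: none
Why: acid-catalysed acetal cleavage (MOM removal by transacetalisation to methanol), the usual last step for prenylated flavanones; brief exposure to dilute acid should neither cyclise the C8 prenyl group onto the C7 hydroxyl nor open the flavanone at C2, and base is avoided to prevent racemisation through the chalcone.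

**Compound list**

1 | phloroglucinol (benzene-1,3,5-triol) | Oc1cc(O)cc(O)c1 | starting material
2 | chloromethyl methyl ether | COCCl | starting material
3 | 3,5-bis(methoxymethoxy)phenol | COCOc1cc(O)cc(OCOC)c1 | intermediate
4 | prenyl bromide (1-bromo-3-methylbut-2-ene) | CC(C)=CCBr | starting material
5 | 3,5-bis(methoxymethoxy)-2-(3-methylbut-2-en-1-yl)phenol | CC(C)=CCc1c(O)cc(OCOC)cc1OCOC | intermediate
6 | paraformaldehyde (written as formaldehyde) | C=O | starting material
7 | 2-(hydroxymethyl)-3,5-bis(methoxymethoxy)-6-(3-methylbut-2-en-1-yl)phenol (present as its magnesium phenoxide; not isolated) | CC(C)=CCc1c(OCOC)cc(OCOC)c(CO)c1O | intermediate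
8 | 2-hydroxy-4,6-bis(methoxymethoxy)-3-(3-methylbut-2-en-1-yl)benzaldehyde | CC(C)=CCc1c(OCOC)cc(OCOC)c(C=O)c1O | intermediate
9 | trimethyl orthoformate | COC(OC)OC | starting material
10 | 2-(dimethoxymethyl)-3,5-bis(methoxymethoxy)-6-(3-methylbut-2-en-1-yl)phenol | CC(C)=CCc1c(OCOC)cc(OCOC)c(C(OC)OC)c1O | intermediate
11 | 4-bromophenol | Oc1ccc(Br)cc1 | starting material
12 | isoprene | C=CC(C)=C | starting material
13 | 4-bromo-2-(3-methylbut-2-en-1-yl)phenol (not isolated) | CC(C)=CCc1cc(Br)ccc1O | intermediate
14 | 6-bromo-2,2-dimethylchroman | CC1(C)CCc2cc(Br)ccc2O1 | intermediate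
15 | vinylboronic acid pinacol ester (4,4,5,5-tetramethyl-2-vinyl-1,3,2-dioxaborolane) | C=CB1OC(C)(C)C(C)(C)O1 | starting material
16 | 2,2-dimethyl-6-vinylchroman | C=Cc1ccc2c(c1)CCC(C)(C)O2 | intermediate
17 | 6-(methoxymethylidene)-3,5-bis(methoxymethoxy)-2-(3-methylbut-2-en-1-yl)cyclohexa-2,4-dien-1-one (4-methoxy ortho-quinone methide, present as its O-protonated ion pair with the chiral anion; geometry of the exocyclic double bond not fixed; not isolated) | O=C1C(CC=C(C)C)=C(OCOC)C=C(OCOC)C1=COC | intermediate
18 | (2S,4S)-2-(2,2-dimethylchroman-6-yl)-4-methoxy-5,7-bis(methoxymethoxy)-8-(3-methylbut-2-en-1-yl)chroman (2,4-cis) | CC(C)=CCc1c(OCOC)cc(OCOC)c2c1O[C@H](c1ccc3c(c1)CCC(C)(C)O3)C[C@@H]2OC | intermediate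
19 | (2S)-2-(2,2-dimethylchroman-6-yl)-4-methoxy-5,7-bis(methoxymethoxy)-8-(3-methylbut-2-en-1-yl)chroman-4-ol (hemiketal, C4 configuration not defined; not isolated) | CC(C)=CCc1c(OCOC)cc(OCOC)c2c1O[C@H](c1ccc3c(c1)CCC(C)(C)O3)CC2(O)OC | intermediate
20 | (2S)-2-(2,2-dimethylchroman-6-yl)-5,7-bis(methoxymethoxy)-8-(3-methylbut-2-en-1-yl)chroman-4-one | CC(C)=CCc1c(OCOC)cc(OCOC)c2c1O[C@H](c1ccc3c(c1)CCC(C)(C)O3)CC2=O | intermediate
21 | euchrenone a16, (2S)-2-(2,2-dimethylchroman-6-yl)-5,7-dihydroxy-8-(3-methylbut-2-en-1-yl)chroman-4-one | CC(C)=CCc1c(O)cc(O)c2c1O[C@H](c1ccc3c(c1)CCC(C)(C)O3)CC2=O | target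

**Summary**

Total step count: 9. Longest linear sequence: 7 steps (steps 1, 2, 3, 4, 7, 8, 9); steps 5 and 6 form the second branch.

**Steps most likely to fail, with fallbacks**

Step 7 (Proposed new method). The chiral anion may discriminate the faces of the methide poorly. The acid needed for turnover may also cleave MOM groups, cyclise the prenyl group onto the free phenol or oligomerise the styrene. The cis preference of the ring closure may be eroded by the C5 substituent. The fallback uses the known racemic reaction and sets out from aldehyde 8 and styrene 16. With trimethyl orthoformate 9 and catalytic TfOH (1 mol %) in CH2Cl2 at −40 °C, acetal 10 forms in the flask and should give the racemic 2,4-cis cycloadduct F1. DDQ in wet CH2Cl2, as in step 8, should turn it into the racemic flavanone F2. Kinetic resolution by Noyori asymmetric transfer hydrogenation with RuCl[(R,R)-TsDPEN](p-cymene) in HCO2H/Et3N is expected to reduce the (2R)-enantiomer to the (2R,4R)-configured cis flavan-4-ol F3; the catalyst enantiomer would be confirmed on a small scale. The (2S)-ketone stays unreduced and is separated, and the route is rejoined at 20.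

Step 8. Hydride abstraction may compete at C2 (para-alkoxybenzylic and next to O1), at the benzylic CH2 of the prenyl group or of the chroman, or the product may be oxidised further towards the flavone. The fallback separates ionisation from oxidation and sets out from 18. Solvolysis of the C4 methyl ether with PPTS in THF/H2O at rt should give the (2S)-flavan-4-ol F4 as a mixture of C4 epimers, both of which are usable. Dess–Martin periodinane with NaHCO3 in CH2Cl2 at 0 °C should then oxidise the alcohol, and the route is rejoined at 20.

Step 2. O-alkylation, attack at the para carbon between the two MOM ethers and double prenylation may outrun the wanted ortho C-alkylation. The fallback replaces direct C-alkylation by O-alkylation and sigmatropic rearrangement, and sets out from 3. 3-Chloro-3-methylbut-1-yne with K2CO3, KI and catalytic CuI in acetone at reflux should give the 1,1-dimethylpropargyl ether F5. Lindlar semi-hydrogenation (H2, Pd/CaCO3 poisoned with Pb(OAc)2, quinoline, EtOAc) should give the 1,1-dimethylallyl ether F6. Aromatic Claisen rearrangement in toluene at 110 °C moves the allyl unit, with inversion, to one of the two equivalent ortho carbons, and the route is rejoined at 5.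

**Further compounds**

F1 | step 7 | racemic 2,4-cis cycloadduct, rac-(2S,4S)-2-(2,2-dimethylchroman-6-yl)-4-methoxy-5,7-bis(methoxymethoxy)-8-(3-methylbut-2-en-1-yl)chroman (both enantiomers written) | CC(C)=CCc1c(OCOC)cc(OCOC)c2c1O[C@H](c1ccc3c(c1)CCC(C)(C)O3)C[C@@H]2OC.CC(C)=CCc1c(OCOC)cc(OCOC)c2c1O[C@@H](c1ccc3c(c1)CCC(C)(C)O3)C[C@H]2OC
F2 | step 7 | racemic 2-(2,2-dimethylchroman-6-yl)-5,7-bis(methoxymethoxy)-8-(3-methylbut-2-en-1-yl)chroman-4-one | CC(C)=CCc1c(OCOC)cc(OCOC)c2c1OC(c1ccc3c(c1)CCC(C)(C)O3)CC2=O
F3 | step 7 | (2R,4R)-2-(2,2-dimethylchroman-6-yl)-5,7-bis(methoxymethoxy)-8-(3-methylbut-2-en-1-yl)chroman-4-ol (2,4-cis) | CC(C)=CCc1c(OCOC)cc(OCOC)c2c1O[C@@H](c1ccc3c(c1)CCC(C)(C)O3)C[C@H]2O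
F4 | step 8 | (2S)-2-(2,2-dimethylchroman-6-yl)-5,7-bis(methoxymethoxy)-8-(3-methylbut-2-en-1-yl)chroman-4-ol (mixture of C4 epimers) | CC(C)=CCc1c(OCOC)cc(OCOC)c2c1O[C@H](c1ccc3c(c1)CCC(C)(C)O3)CC2O
F5 | step 2 | 1,3-bis(methoxymethoxy)-5-(2-methylbut-3-yn-2-yloxy)benzene | C#CC(C)(C)Oc1cc(OCOC)cc(OCOC)c1
F6 | step 2 | 1,3-bis(methoxymethoxy)-5-(2-methylbut-3-en-2-yloxy)benzene | C=CC(C)(C)Oc1cc(OCOC)cc(OCOC)c1
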